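**Retrosynthetic overview**
- Last step: global O-debenzylation. Before it, the C4–aryl bond is made by acid-catalysed Friedel–Crafts union of a (2S)-flavan-4-ol with 9-phenylnonanoyl-phloroglucinol (2,4-trans by axial attack on the C4 cation).
- The flavan-4-ol comes from the (2S)-flavanone; C2 is fixed by transfer-hydrogenative kinetic resolution of the racemic flavanone.
- Key C–C bond: intermolecular Claisen–Schmidt aldol condensation of the ring A acetophenone with the ring B aldehyde gives the chalcone (C2–C3 bond).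
- Ring order: only ring C (the pyran) is built, by oxa-Michael closure of the chalcone; rings A and B, the phloroglucinol ring and the terminal phenyl are bought.
- Acylphloroglucinol: Friedel–Crafts acylation of phloroglucinol with 9-phenylnonanoyl chloride, made from monomethyl azelate and benzene.

Assumption: (+)-myristinin D is the (2S,4R)-2,4-trans isomer encoded by the SMILES; the sign of rotation is taken from the name only.

**Route**

Step 1
Reactants: 1 monomethyl azelate (9-methoxy-9-oxononanoic acid)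
Product: 2 methyl 9-chloro-9-oxononanoate
Conditions: (COCl)2 (1.3 equiv), DMF (cat.), CH2Cl2, 0 °C → rt; evaporate, use crude
Reagents that add atoms: oxalyl chloride, O=C(Cl)C(=O)Cl
Why: Acid chloride formation (Vilsmeier-type catalysis by DMF) activates only the free acid end; the methyl ester is inert.

Step 2
Reactants: 2 methyl 9-chloro-9-oxononanoate; 3 benzene
Product: 4 methyl 9-oxo-9-phenylnonanoate
Conditions: AlCl3 (2.2 equiv), benzene (solvent), 0 °C → rt; ice/HCl
Reagents that add atoms: none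
Why: Friedel–Crafts acylation stops at monoacylation because the aryl ketone deactivates the ring, and the ester survives as its AlCl3 complex.

Step 3
Reactants: 4 methyl 9-oxo-9-phenylnonanoate
Product: 6 methyl 9-phenylnonanoate, via benzylic alcohol 5 (not isolated)
Conditions: Et3SiH (3 equiv), TFA, rt → 50 °C
Reagents that add atoms: none
Why: Ionic hydrogenation reduces the aryl ketone to the methylene through the benzylic alcohol and its cation, and leaves the ester alone.

Step 4
Reactants: 6 methyl 9-phenylnonanoate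
Product: 7 9-phenylnonanoic acid
Conditions: LiOH·H2O, THF/MeOH/H2O, rt; then 1 M HCl
Reagents that add atoms: lithium hydroxide, [Li+].[OH-]
Why: Plain ester saponification with no competing functionality.

Step 5
Reactants: 7 9-phenylnonanoic acid
Product: 8 9-phenylnonanoyl chloride
Conditions: (COCl)2 (1.3 equiv), DMF (cat.), CH2Cl2, 0 °C → rt; evaporate, use crude
Reagents that add atoms: oxalyl chloride, O=C(Cl)C(=O)Cl
Why: Standard acid chloride formation giving only gaseous by-products.

Step 6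
Reactants: 8 9-phenylnonanoyl chloride; 9 phloroglucinol (anhydrous, 1.3 equiv)
Product: 10 9-phenyl-1-(2,4,6-trihydroxyphenyl)nonan-1-one
Conditions: AlCl3 (4 equiv), PhNO2/CH2Cl2, 0 → 50 °C; ice/HCl
Reagents that add atoms: none
Why: Friedel–Crafts C-acylation of the very electron-rich triphenol stops after one acyl group because the chelated ketone deactivates the ring.

Step 7
Reactants: 11 2,4-dihydroxyacetophenone
Product: 12 1-[4-(benzyloxy)-2-hydroxyphenyl]ethan-1-one
Conditions: BnBr (1.05 equiv), K2CO3 (1.1 equiv), acetone, reflux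
Reagents that add atoms: benzyl bromide, BrCc1ccccc1
Why: Williamson etherification is selective for the 4-OH because the 2-OH is tied up in a hydrogen bond to the carbonyl.

Step 8
Reactants: 12 1-[4-(benzyloxy)-2-hydroxyphenyl]ethan-1-one; 13 4-(benzyloxy)benzaldehyde
Product: 15 (2E)-1-[4-(benzyloxy)-2-hydroxyphenyl]-3-[4-(benzyloxy)phenyl]prop-2-en-1-one, via β-hydroxy ketone 14 (not isolated)
Conditions: KOH (50% aq, 10 equiv), EtOH, rt, 48 h; then HCl
Reagents that add atoms: none
Why: Claisen–Schmidt crossed aldol condensation between the only enolisable ketone and a non-enolisable aldehyde, followed by dehydration to the conjugated E-chalcone; no stereocentre remains.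

Step 9
Reactants: 15 (2E)-1-[4-(benzyloxy)-2-hydroxyphenyl]-3-[4-(benzyloxy)phenyl]prop-2-en-1-one
Product: 16 racemic 7-(benzyloxy)-2-[4-(benzyloxy)phenyl]chroman-4-one
Conditions: NaOAc (10 equiv), EtOH, reflux, 24–48 h; recovered 15 recycled
Reagents that add atoms: none
Why: Base-mediated intramolecular oxa-Michael addition of the 2'-phenoxide (chalcone–flavanone isomerisation) closes ring C and gives C2 as a racemate.

Step 10
Reactants: 16 racemic 7-(benzyloxy)-2-[4-(benzyloxy)phenyl]chroman-4-one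
Product: 17 (2S)-7-(benzyloxy)-2-[4-(benzyloxy)phenyl]chroman-4-one (recovered unreacted enantiomer)
Conditions: RuCl[(R,R)-TsDPEN](p-cymene) (1 mol %), HCO2H/Et3N (5:2), EtOAc, 40 °C, stopped at 52–55% conversion (chiral HPLC); chromatography, recrystallisation
Reagents that add atoms: none
Why: Noyori asymmetric transfer hydrogenation used as a kinetic resolution: the (R,R)-catalyst reduces the (2R)-ketone quickly to the (2R,4R)-cis-alcohol, so the (2S)-ketone is left in high ee and C2 is fixed by selection.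

Step 11
Reactants: 17 (2S)-7-(benzyloxy)-2-[4-(benzyloxy)phenyl]chroman-4-one
Product: 18 (2S,4S)-7-(benzyloxy)-2-[4-(benzyloxy)phenyl]chroman-4-ol (2,4-cis)
Conditions: NaBH4, THF/MeOH (1:1), 0 °C
Reagents that add atoms: none
Why: Hydride reduction with axial attack gives the diequatorial cis-alcohol without touching C2; the C4 configuration is erased in the next step, so any trans isomer is carried along.

Step 12
Reactants: 18 (2S,4S)-7-(benzyloxy)-2-[4-(benzyloxy)phenyl]chroman-4-ol; 10 9-phenyl-1-(2,4,6-trihydroxyphenyl)nonan-1-one (3 equiv)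
Product: 20 1-{3-[(2S,4R)-7-(benzyloxy)-2-[4-(benzyloxy)phenyl]chroman-4-yl]-2,4,6-trihydroxyphenyl}-9-phenylnonan-1-one, via flavan-4-yl cation 19 (not isolated)
Conditions: TsOH·H2O (20 mol %), CH2Cl2/MeCN (1:1), 0 °C → rt; chromatography removes the minor 2,4-cis isomer and excess 10
Reagents that add atoms: none
Why: Dehydrative Friedel–Crafts alkylation: acid ionises the C4–OH (water leaves) to the benzylic cation stabilised by O1 and the para 7-OBn. One of the two equivalent free ring carbons of 10 attacks it pseudo-axially on the half-chair with the 2-aryl group equatorial, which gives the 2,4-trans (4R) product with C2 untouched.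

Step 13
Reactants: 20 1-{3-[(2S,4R)-7-(benzyloxy)-2-[4-(benzyloxy)phenyl]chroman-4-yl]-2,4,6-trihydroxyphenyl}-9-phenylnonan-1-one
Product: 21 (+)-myristinin D
Conditions: H2 (1 atm), 10% Pd/C, EtOAc/MeOH (1:1), rt
Reagents that add atoms: none
Why: Hydrogenolysis of the two aryl benzyl ethers under mild conditions that spare the chelated aryl ketone, the chroman C–O bond and both stereocentres.

**Compound list**

1 | monomethyl azelate (9-methoxy-9-oxononanoic acid) | COC(=O)CCCCCCCC(=O)O | starting material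
2 | methyl 9-chloro-9-oxononanoate | COC(=O)CCCCCCCC(=O)Cl | intermediate
3 | benzene | c1ccccc1 | starting material
4 | methyl 9-oxo-9-phenylnonanoate | COC(=O)CCCCCCCC(=O)c1ccccc1 | intermediate
5 | methyl 9-hydroxy-9-phenylnonanoate (racemic, not isolated) | COC(=O)CCCCCCCC(O)c1ccccc1 | intermediate
6 | methyl 9-phenylnonanoate | COC(=O)CCCCCCCCc1ccccc1 | intermediate
7 | 9-phenylnonanoic acid | OC(=O)CCCCCCCCc1ccccc1 | intermediate
8 | 9-phenylnonanoyl chloride | ClC(=O)CCCCCCCCc1ccccc1 | intermediate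
9 | phloroglucinol (benzene-1,3,5-triol) | Oc1cc(O)cc(O)c1 | starting material
10 | 9-phenyl-1-(2,4,6-trihydroxyphenyl)nonan-1-one | O=C(CCCCCCCCc1ccccc1)c1c(O)cc(O)cc1O | intermediate
11 | 2,4-dihydroxyacetophenone | CC(=O)c1ccc(O)cc1O | starting material
12 | 1-[4-(benzyloxy)-2-hydroxyphenyl]ethan-1-one | CC(=O)c1ccc(OCc2ccccc2)cc1O | intermediate
13 | 4-(benzyloxy)benzaldehyde | O=Cc1ccc(OCc2ccccc2)cc1 | starting material
14 | 1-[4-(benzyloxy)-2-hydroxyphenyl]-3-[4-(benzyloxy)phenyl]-3-hydroxypropan-1-one (racemic aldol adduct, not isolated) | O=C(CC(O)c1ccc(OCc2ccccc2)cc1)c1ccc(OCc2ccccc2)cc1O | intermediate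
15 | (2E)-1-[4-(benzyloxy)-2-hydroxyphenyl]-3-[4-(benzyloxy)phenyl]prop-2-en-1-one (chalcone) | O=C(/C=C/c1ccc(OCc2ccccc2)cc1)c1ccc(OCc2ccccc2)cc1O | intermediate
16 | racemic 7-(benzyloxy)-2-[4-(benzyloxy)phenyl]chroman-4-one | O=C1CC(c2ccc(OCc3ccccc3)cc2)Oc2cc(OCc3ccccc3)ccc12 | intermediate
17 | (2S)-7-(benzyloxy)-2-[4-(benzyloxy)phenyl]chroman-4-one | O=C1C[C@@H](c2ccc(OCc3ccccc3)cc2)Oc2cc(OCc3ccccc3)ccc12 | intermediate
18 | (2S,4S)-7-(benzyloxy)-2-[4-(benzyloxy)phenyl]chroman-4-ol (cis) | O[C@H]1C[C@@H](c2ccc(OCc3ccccc3)cc2)Oc2cc(OCc3ccccc3)ccc12 | intermediate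
19 | (2S)-7-(benzyloxy)-2-[4-(benzyloxy)phenyl]chroman-4-ylium (benzylic cation, not isolated) | [CH+]1C[C@@H](c2ccc(OCc3ccccc3)cc2)Oc2cc(OCc3ccccc3)ccc12 | intermediate
20 | 1-{3-[(2S,4R)-7-(benzyloxy)-2-[4-(benzyloxy)phenyl]chroman-4-yl]-2,4,6-trihydroxyphenyl}-9-phenylnonan-1-one (2,4-trans) | O=C(CCCCCCCCc1ccccc1)c1c(O)cc(O)c([C@@H]2C[C@@H](c3ccc(OCc4ccccc4)cc3)Oc3cc(OCc4ccccc4)ccc32)c1O | intermediate
21 | (+)-myristinin D, 1-{2,4,6-trihydroxy-3-[(2S,4R)-7-hydroxy-2-(4-hydroxyphenyl)chroman-4-yl]phenyl}-9-phenylnonan-1-one | O=C(CCCCCCCCc1ccccc1)c1c(O)cc(O)c([C@@H]2C[C@@H](c3ccc(O)cc3)Oc3cc(O)ccc32)c1O | target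

**Totals**

Total step count: 13.
Longest linear sequence: 8 steps (steps 1–6, then 12 and 13, from monomethyl azelate); the flavan arm is 7 steps (steps 7–13).

**Three steps most likely to fail**

Step 12 (Friedel–Crafts union). Risks are an unfavourable trans/cis ratio, double alkylation of 10, elimination of 18 to the flav-3-ene, attack of the cation on ring A of a second flavan, and poor solubility of the free triphenol. The fallback sets out from 10 (18 stays the electrophile) and comes back at 21. Compound 10 is selectively dibenzylated (BnBr 2.1 equiv, K2CO3, acetone, reflux; the chelated ortho-OH stays free) to 1-[2,4-bis(benzyloxy)-6-hydroxyphenyl]-9-phenylnonan-1-one F1. F1 dissolves fully in CH2Cl2 and is coupled with 18 under Lewis-acid activation at low temperature (BF3·OEt2, CH2Cl2, −78 → −30 °C). This gives mainly 1-{4,6-bis(benzyloxy)-3-[(2S,4R)-7-(benzyloxy)-2-[4-(benzyloxy)phenyl]chroman-4-yl]-2-hydroxyphenyl}-9-phenylnonan-1-one F2; attack at the other free ring position gives a regioisomer that converges on the same final product. H2 with Pd/C in EtOAc/MeOH then removes all four benzyl groups and gives 21.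

Step 10 (kinetic resolution). Risks are a lower selectivity factor for this bis-benzyloxy substrate, the need for exact conversion control, and the 50% ceiling. The fallback sets out from 16 and comes back at 18, replacing the catalytic resolution by separation of covalent diastereomers. Compound 16 is reduced (NaBH4, THF/MeOH, 0 °C) to racemic cis-7-(benzyloxy)-2-[4-(benzyloxy)phenyl]chroman-4-ol F3. F3 is esterified with (2S)-2-methoxy-2-phenylacetic acid (DCC, DMAP 5 mol %, CH2Cl2, 0 °C) to give (2S,4S)-7-(benzyloxy)-2-[4-(benzyloxy)phenyl]chroman-4-yl (2S)-2-methoxy-2-phenylacetate F4 and (2R,4R)-7-(benzyloxy)-2-[4-(benzyloxy)phenyl]chroman-4-yl (2S)-2-methoxy-2-phenylacetate F5. These are separated by crystallisation or by chromatography on Et3N-deactivated silica (the benzylic esters are acid-labile) and assigned by the O-methylmandelate NMR model. LiOH in THF/H2O at 0 °C cleaves F4 to 18.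

Step 13 (final hydrogenolysis). Risks are reductive opening of the benzylic C2–O1 bond of the 2,4-diarylchroman, slow debenzylation of the hindered polyphenol, and air-sensitivity of the product on long reaction times. The fallback sets out from 17 and comes back at 21, moving the hydrogenolysis to the simple flavanone and making the last deprotection fluoride-based. Compound 17 is debenzylated (H2, Pd/C, EtOAc) to (2S)-7-hydroxy-2-(4-hydroxyphenyl)chroman-4-one F6. F6 is silylated at once (i-Pr3SiCl, imidazole, DMF, 0 °C, to limit base-induced racemisation) to (2S)-7-[(triisopropylsilyl)oxy]-2-{4-[(triisopropylsilyl)oxy]phenyl}chroman-4-one F7. NaBH4 in THF/EtOH at 0 °C gives (2S,4S)-7-[(triisopropylsilyl)oxy]-2-{4-[(triisopropylsilyl)oxy]phenyl}chroman-4-ol F8. Coupling with 10 as in step 12 gives 1-{2,4,6-trihydroxy-3-[(2S,4R)-7-[(triisopropylsilyl)oxy]-2-{4-[(triisopropylsilyl)oxy]phenyl}chroman-4-yl]phenyl}-9-phenylnonan-1-one F9. Bu4NF buffered with AcOH in THF at 0 °C then releases 21.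

**Further compounds**

F1 | step 12 | 1-[2,4-bis(benzyloxy)-6-hydroxyphenyl]-9-phenylnonan-1-one | O=C(CCCCCCCCc1ccccc1)c1c(O)cc(OCc2ccccc2)cc1OCc1ccccc1
F2 | step 12 | 1-{4,6-bis(benzyloxy)-3-[(2S,4R)-7-(benzyloxy)-2-[4-(benzyloxy)phenyl]chroman-4-yl]-2-hydroxyphenyl}-9-phenylnonan-1-one | O=C(CCCCCCCCc1ccccc1)c1c(OCc2ccccc2)cc(OCc2ccccc2)c([C@@H]2C[C@@H](c3ccc(OCc4ccccc4)cc3)Oc3cc(OCc4ccccc4)ccc32)c1O
F3 | step 10 | racemic cis-7-(benzyloxy)-2-[4-(benzyloxy)phenyl]chroman-4-ol (both enantiomers written) | O[C@H]1C[C@@H](c2ccc(OCc3ccccc3)cc2)Oc2cc(OCc3ccccc3)ccc12.O[C@@H]1C[C@H](c2ccc(OCc3ccccc3)cc2)Oc2cc(OCc3ccccc3)ccc12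
F4 | step 10 | (2S,4S)-7-(benzyloxy)-2-[4-(benzyloxy)phenyl]chroman-4-yl (2S)-2-methoxy-2-phenylacetate | CO[C@H](C(=O)O[C@H]1C[C@@H](c2ccc(OCc3ccccc3)cc2)Oc2cc(OCc3ccccc3)ccc12)c1ccccc1
F5 | step 10 | (2R,4R)-7-(benzyloxy)-2-[4-(benzyloxy)phenyl]chroman-4-yl (2S)-2-methoxy-2-phenylacetate | CO[C@H](C(=O)O[C@@H]1C[C@H](c2ccc(OCc3ccccc3)cc2)Oc2cc(OCc3ccccc3)ccc12)c1ccccc1
F6 | step 13 | (2S)-7-hydroxy-2-(4-hydroxyphenyl)chroman-4-one | O=C1C[C@@H](c2ccc(O)cc2)Oc2cc(O)ccc12
F7 | step 13 | (2S)-7-[(triisopropylsilyl)oxy]-2-{4-[(triisopropylsilyl)oxy]phenyl}chroman-4-one | O=C1C[C@@H](c2ccc(O[Si](C(C)C)(C(C)C)C(C)C)cc2)Oc2cc(O[Si](C(C)C)(C(C)C)C(C)C)ccc12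
F8 | step 13 | (2S,4S)-7-[(triisopropylsilyl)oxy]-2-{4-[(triisopropylsilyl)oxy]phenyl}chroman-4-ol | O[C@H]1C[C@@H](c2ccc(O[Si](C(C)C)(C(C)C)C(C)C)cc2)Oc2cc(O[Si](C(C)C)(C(C)C)C(C)C)ccc12
F9 | step 13 | 1-{2,4,6-trihydroxy-3-[(2S,4R)-7-[(triisopropylsilyl)oxy]-2-{4-[(triisopropylsilyl)oxy]phenyl}chroman-4-yl]phenyl}-9-phenylnonan-1-one | O=C(CCCCCCCCc1ccccc1)c1c(O)cc(O)c([C@@H]2C[C@@H](c3ccc(O[Si](C(C)C)(C(C)C)C(C)C)cc3)Oc3cc(O[Si](C(C)C)(C(C)C)C(C)C)ccc32)c1O
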